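**Strategy.** Numbering runs from the lactone carbonyl (C1) along the ring to C41 and on to C50. The route rests on cutting the C18–C19 bond of the C17–C19 hydroxy–methyl–hydroxy triad, the only aldol retron inside the 42-membered macrolactone ring. A reagent-controlled boron macro-aldol between a C17 ethyl ketone and a non-enolisable C19 ynal closes this ring in one operation and sets C18 and C19 (syn); hydroxyl-directed reduction then sets C17. The precursor is an acyclic triyne ester: an all-anti C4–C18 polyol ketone (dithiane relay couplings) joined to a C19–C50 chain (epoxide openings) through a C41 propiolate and a Sonogashira coupling. One Lindlar reduction finally converts the three alkynes into Z alkenes.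

Key step: step 31

Remark: "configured as in the target" means the same spatial arrangement at the carbon of that target number; TBS = tert-butyldimethylsilyl, PMB = 4-methoxybenzyl; 4-methoxybenzyl propargyl ether and both enantiomers of 2-(2-bromoethyl)oxirane are assumed to be purchasable.

**West fragment (C4–C18)**

Step 1
Reactants: 1 (S)-epichlorohydrin
Product: 3 (S)-2-allyloxirane, via chlorohydrin 2 (not isolated)
Conditions: vinylmagnesium bromide, CuI (10 mol %), THF, −40 °C; then aq NaOH, 0 °C to rt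
Reagents that add atoms: vinylmagnesium bromide, C=C[Mg]Br
Why: Copper-catalysed Grignard opening at the epoxide CH2 and base closure of the chlorohydrin onto the former CH2Cl carbon should give the C5–C8 epoxide, with C7 carried unchanged from 1 because no bond at the stereocentre is broken.

Step 2
Reactants: 4 (R)-epichlorohydrin; 5 2-bromobut-1-ene
Product: 7 (R)-2-(2-methylidenebutyl)oxirane, via chlorohydrin 6 (not isolated)
Conditions: 5, Mg, THF; CuI (10 mol %), 4, −40 °C; then aq NaOH, rt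
Reagents that add atoms: none
Why: The same copper-catalysed Grignard opening and chlorohydrin closure should give the C14–C18 epoxide, in which C15 comes from 4 and the 1,1-disubstituted alkene masks the C17 ethyl ketone.

Step 3
Reactants: 7 (R)-2-(2-methylidenebutyl)oxirane; 8 2-(tert-butyldimethylsilyl)-1,3-dithiane; 4 (R)-epichlorohydrin
Product: 11 C10–C18 epoxy dithiane, via lithiodithiane 9 (not isolated), via chloroalkoxide 10 (not isolated)
Conditions: 8, t-BuLi, Et2O, −78 to −45 °C; 7, −78 to −25 °C; then 4, HMPA, THF, −78 °C to rt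
Reagents that add atoms: none
Why: In this dithiane linchpin coupling lithiated 8 opens 7 at C14, HMPA triggers the 1,4-Brook rearrangement that silylates the C15 oxygen and regenerates a C13 carbanion, and this opens 4 at its epoxide CH2 (C12) before the alkoxide closes onto C10, so that C11 and C15 both come from the chiral pool.

Step 4
Reactants: 8 2-(tert-butyldimethylsilyl)-1,3-dithiane; 3 (S)-2-allyloxirane; 11 C10–C18 epoxy dithiane
Product: 13 C5–C18 bis(dithiane) alcohol, via lithiodithiane 12 (not isolated)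
Conditions: 8, t-BuLi, Et2O, −78 to −45 °C; 3, −78 to −25 °C; then 11, HMPA, THF, −78 to 0 °C
Reagents that add atoms: none
Why: A second relay coupling (opening of 3 at C8, Brook silylation of the C7 oxygen, opening of 11 at C10) should assemble the C5–C18 chain and leave only the C11 hydroxyl free as the director for step 6.

Step 5
Reactants: 13 C5–C18 bis(dithiane) alcohol
Product: 14 C5–C18 hydroxy diketone
Conditions: MeI, CaCO3, MeCN/H2O (9:1), 45 °C
Reagents that add atoms: water, O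
Why: Alkylative hydrolysis (S-methylation, then attack of water) should unmask the C9 and C13 ketones under buffered neutral conditions that spare both alkenes, the silyl ethers and the β-hydroxy ketone.

Step 6
Reactants: 14 C5–C18 hydroxy diketone
Product: 15 C5–C18 anti,anti-triol
Conditions: Me4NBH(OAc)3, MeCN/AcOH (1:1), −30 °C
Reagents that add atoms: none
Why: In this Evans–Saksena reduction the C11 hydroxyl binds the acetoxyborohydride and delivers hydride intramolecularly through chair transition states to both flanking ketones, which should give the 9,11-anti and 11,13-anti relationships of the target.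

Step 7
Reactants: 15 C5–C18 anti,anti-triol
Product: 16 C5–C18 pentakis(TBS ether) diene
Conditions: TBSOTf, 2,6-lutidine, CH2Cl2, −78 to 0 °C
Reagents that add atoms: tert-butyldimethylsilyl triflate, CC(C)(C)[Si](C)(C)OS(=O)(=O)C(F)(F)F
Why: Silyl triflate with a hindered base should silylate all three secondary hydroxyls while no carbonyl group is present.

Step 8
Reactants: 16 C5–C18 pentakis(TBS ether) diene
Product: 17 C5–C18 keto aldehyde
Conditions: O3, CH2Cl2, −78 °C; then PPh3, −78 °C to rt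
Reagents that add atoms: ozone, [O-][O+]=O
Why: Ozonolysis with reductive work-up should cleave both alkenes at once, the vinyl group to the C5 aldehyde and the 1,1-disubstituted alkene to the C17 ethyl ketone.

Step 9
Reactants: 17 C5–C18 keto aldehyde
Product: 18 C4–C18 (Z)-vinyl iodide ethyl ketone
Conditions: EtPPh3I, n-BuLi, THF, 0 °C; I2, −78 °C; NaHMDS, −20 °C; then 17, −78 to −20 °C
Reagents that add atoms: ethyltriphenylphosphonium iodide, CC[P+](c1ccccc1)(c1ccccc1)c1ccccc1.[I-]; iodine, II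
Why: Stork–Zhao-type Wittig olefination with the α-iodo ylide should convert the aldehyde (faster than the ketone) into the (Z)-2-iodoalkene, iodine cis to C6, which fixes the C4=C5 geometry.

**East fragment (C19–C50)**

Step 10
Reactants: 19 4-methoxybenzyl propargyl ether; 20 (R)-2-(2-bromoethyl)oxirane
Product: 21 C19–C25 bromo alcohol
Conditions: 19, n-BuLi, THF, −78 °C; BF3·OEt2; then 20, −78 °C
Reagents that add atoms: none
Why: Yamaguchi–Hirao alkynylation (alkynyl borate opening of the epoxide at its CH2, the primary bromide untouched at −78 °C) should form C21–C22 with C23 taken from 20.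

Step 11
Reactants: 21 C19–C25 bromo alcohol
Product: 22 C19–C25 bromide TBS ether
Conditions: TBSOTf, 2,6-lutidine, CH2Cl2, −78 °C
Reagents that add atoms: tert-butyldimethylsilyl triflate, CC(C)(C)[Si](C)(C)OS(=O)(=O)C(F)(F)F
Why: Standard silylation of the secondary C23 hydroxyl.

Step 12
Reactants: 22 C19–C25 bromide TBS ether; 1 (S)-epichlorohydrin
Product: 24 C19–C28 epoxide, via chlorohydrin 23 (not isolated)
Conditions: 22, Mg, THF; CuI (10 mol %), 1, −40 °C; then aq NaOH, rt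
Reagents that add atoms: none
Why: The γ-silyloxy Grignard reagent should open the epoxide CH2 (C26) under copper catalysis faster than it attacks the propargylic ether or the alkyne, and base closure gives the C27–C28 epoxide with C27 from 1.

Step 13
Reactants: 25 trimethylsilylacetylene; 26 1,5-dibromopentane
Product: 27 (7-bromohept-1-yn-1-yl)trimethylsilane
Conditions: 25, n-BuLi, THF, −78 °C; then 26 (3 equiv), DMPU, −78 °C to rt
Reagents that add atoms: none
Why: SN2 alkylation of the lithium acetylide with excess dibromide should give the monoalkylated C33–C39 chain.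

Step 14
Reactants: 27 (7-bromohept-1-yn-1-yl)trimethylsilane; 28 (S)-2-(2-bromoethyl)oxirane
Product: 29 C29–C39 bromo alcohol
Conditions: 27, Mg, THF; CuI (10 mol %), 28, −40 °C
Reagents that add atoms: none
Why: Copper-catalysed Grignard opening of the epoxide CH2 (C32) is expected to outrun coupling at the primary bromide at this temperature and forms C32–C33 with C31 taken from 28.

Step 15
Reactants: 29 C29–C39 bromo alcohol
Product: 30 C29–C39 bromide TBS ether
Conditions: TBSOTf, 2,6-lutidine, CH2Cl2, −78 °C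
Reagents that add atoms: tert-butyldimethylsilyl triflate, CC(C)(C)[Si](C)(C)OS(=O)(=O)C(F)(F)F
Why: Standard silylation of the secondary C31 hydroxyl.

Step 16
Reactants: 30 C29–C39 bromide TBS ether; 24 C19–C28 epoxide
Product: 32 C19–C39 alkynol, via silylalkyne alcohol 31 (not isolated)
Conditions: 30, Mg, THF; CuI (10 mol %), 24, −40 to −20 °C; then MeOH, K2CO3, rt
Reagents that add atoms: none
Why: Copper-catalysed Grignard opening of 24 at C28 should form C28–C29 and free the C27 hydroxyl, and basic methanolysis then removes the alkynyl trimethylsilyl group.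

Step 17
Reactants: 32 C19–C39 alkynol
Product: 33 C19–C39 alkyne tris(TBS ether)
Conditions: TBSOTf, 2,6-lutidine, CH2Cl2, −78 to 0 °C
Reagents that add atoms: tert-butyldimethylsilyl triflate, CC(C)(C)[Si](C)(C)OS(=O)(=O)C(F)(F)F
Why: Silylation of the C27 hydroxyl, the terminal alkyne being inert to the silyl triflate.

Step 18
Reactants: 34 6-bromohex-1-ene; 35 (R)-propylene oxide
Product: 36 (R)-non-8-en-2-ol
Conditions: 34, Mg, THF; CuI (10 mol %), 35, −30 °C
Reagents that add atoms: none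
Why: Copper-catalysed Grignard opening at the epoxide CH2 should give the C43–C50 chain (plus one alkene carbon) with C49 taken from 35.

Step 19
Reactants: 36 (R)-non-8-en-2-ol
Product: 37 (R)-tert-butyldimethyl(non-8-en-2-yloxy)silane
Conditions: TBSCl, imidazole, DMF, rt
Reagents that add atoms: tert-butyldimethylsilyl chloride, CC(C)(C)[Si](C)(C)Cl
Why: Standard silylation of the secondary alcohol.

Step 20
Reactants: 37 (R)-tert-butyldimethyl(non-8-en-2-yloxy)silane
Product: 38 (R)-7-(tert-butyldimethylsilyloxy)octanal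
Conditions: O3, CH2Cl2, −78 °C; then PPh3
Reagents that add atoms: ozone, [O-][O+]=O
Why: Ozonolysis of the terminal alkene with reductive work-up should give the C43 aldehyde.

Step 21
Reactants: 38 (R)-7-(tert-butyldimethylsilyloxy)octanal; 39 (S)-4-benzyl-3-propanoyloxazolidin-2-one
Product: 40 syn-aldol imide (S)-4-benzyl-3-[(2S,3R,9R)-9-(tert-butyldimethylsilyloxy)-3-hydroxy-2-methyldecanoyl]oxazolidin-2-one
Conditions: 39, Bu2BOTf, i-Pr2NEt, CH2Cl2, −78 to 0 °C; 38, −78 to 0 °C; then H2O2, pH 7 buffer, MeOH, 0 °C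
Reagents that add atoms: none
Why: Evans syn aldol through the Z boron enolate and a chair Zimmerman–Traxler transition state, in which the benzyl auxiliary shields one enolate face, should set C42 and C43 (methyl and hydroxyl syn) as in the target.

Step 22
Reactants: 40 syn-aldol imide
Product: 41 Weinreb amide (2S,3R,9R)-9-(tert-butyldimethylsilyloxy)-3-hydroxy-N-methoxy-N,2-dimethyldecanamide
Conditions: MeNH(OMe)·HCl, AlMe3, THF, 0 °C to rt
Reagents that add atoms: N,O-dimethylhydroxylamine hydrochloride, CNOC.Cl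
Why: Aluminium amide transamidation assisted by the free β-hydroxyl should cleave the auxiliary without epimerising C42.

Step 23
Reactants: 41 Weinreb amide
Product: 42 chloromethyl ketone (3S,4R,10R)-10-(tert-butyldimethylsilyloxy)-1-chloro-4-hydroxy-3-methylundecan-2-one
Conditions: ClCH2I, MeLi·LiBr, THF/Et2O, −78 °C
Reagents that add atoms: chloroiodomethane, ClCI
Why: Chloromethyllithium generated in the flask by iodine–lithium exchange should add once to the Weinreb amide (stable chelated tetrahedral adduct) and so introduce C40 as a chloromethyl ketone.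

Step 24
Reactants: 42 chloromethyl ketone
Product: 44 C40–C50 epoxy alcohol, via chlorodiol 43 (not isolated)
Conditions: Et2BOMe, THF/MeOH (4:1), −78 °C; NaBH4; MeOH co-evaporation; then K2CO3, MeOH, 0 °C
Reagents that add atoms: none
Why: Narasaka–Prasad reduction (external hydride attacks the six-membered boron chelate axially) should set C41 syn to C43, and mild base then closes the vicinal chlorohydrin to the terminal C40–C41 epoxide.

Step 25
Reactants: 44 C40–C50 epoxy alcohol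
Product: 45 C40–C50 epoxide bis(TBS ether)
Conditions: TBSCl, imidazole, DMAP (cat.), DMF, 35 °C
Reagents that add atoms: tert-butyldimethylsilyl chloride, CC(C)(C)[Si](C)(C)Cl
Why: Silyl chloride with imidazole should protect the C43 hydroxyl without opening the epoxide.

Step 26
Reactants: 33 C19–C39 alkyne tris(TBS ether); 45 C40–C50 epoxide bis(TBS ether)
Product: 46 C19–C50 alcohol
Conditions: 33, n-BuLi, THF, −78 °C; BF3·OEt2; then 45, −78 °C
Reagents that add atoms: none
Why: Yamaguchi–Hirao alkynylation at the epoxide CH2 (C40) should form C39–C40 and free exactly one hydroxyl, the C41 carbinol needed for the ester.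

**Union, ring closure and end game**

Step 27
Reactants: 46 C19–C50 alcohol; 47 propiolic acid
Product: 48 C41 propiolate
Conditions: DCC, DMAP (10 mol %), CH2Cl2, −20 to 0 °C
Reagents that add atoms: none
Why: Steglich esterification at low temperature should acylate the only free hydroxyl and install C1–C3 as a terminal alkynoate.

Step 28
Reactants: 48 C41 propiolate; 18 C4–C18 (Z)-vinyl iodide ethyl ketone
Product: 49 seco triyne ketone
Conditions: PdCl2(PPh3)2 (5 mol %), CuI (10 mol %), i-Pr2NEt, THF, 0 °C to rt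
Reagents that add atoms: none
Why: Sonogashira coupling of the terminal alkynoate with the vinyl iodide proceeds with retention of alkene geometry and should join the two halves through the C3–C4 bond.

Step 29
Reactants: 49 seco triyne ketone
Product: 50 seco propargylic alcohol
Conditions: DDQ, CH2Cl2/pH 7 buffer (10:1), 0 °C
Reagents that add atoms: none
Why: Oxidative cleavage of the 4-methoxybenzyl ether should free the C19 hydroxyl without touching silyl ethers, alkynes or the enynoate.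

Step 30
Reactants: 50 seco propargylic alcohol
Product: 51 seco keto ynal
Conditions: Dess–Martin periodinane, NaHCO3, CH2Cl2, 0 °C to rt
Reagents that add atoms: none
Why: Buffered Dess–Martin oxidation should convert the primary propargylic alcohol into the C19 ynal without epimerisation or silyl loss.

Step 31
Reactants: 51 seco keto ynal
Product: 53 macrocyclic aldol, via enol borinate 52 (not isolated)
Conditions: (−)-Ipc2BOTf (freshly made from (+)-α-pinene, BH3·SMe2 and TfOH), i-Pr2NEt, CH2Cl2, −78 °C, slow addition of 51 (final 1 mM), then −78 to −20 °C; H2O2, pH 7 buffer, MeOH, 0 °C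
Reagents that add atoms: none
Why: Ipc2BOTf complexes the C17 ketone and i-Pr2NEt removes a C18 proton to give the Z enol borinate 52, which adds to the non-enolisable C19 ynal through a chair Zimmerman–Traxler transition state before the boron aldolate is cleaved oxidatively. The closest known reaction is the Paterson syn aldol of ethyl ketones with Ipc2BOTf, run here intramolecularly as a macro-aldol. The 42-membered ring (C1–C41 and the lactone oxygen) is closed by attack of the ring enolate carbon C18 on the exocyclic C19=O (enolendo, exo-trig). The Z enolate geometry in the chair sets the 18,19-syn relationship, and the (−)-Ipc ligands are expected to direct the enolate to the Si face of the aldehyde, as in the corresponding allylborations, which gives the target configuration at C18 and C19 by reagent control. The step needs enolisation at C18 and not at C16, which the unhindered ethyl terminus (against C16 next to the C15 silyloxy stereocentre) and the bulk of the reagent should secure, and it needs the aldehyde to act only as electrophile, which the C20–C21 alkyne secures (no α-hydrogen, no Z/E lability). Ring closure over oligomerisation is favoured by slow addition at high dilution.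

Step 32
Reactants: 53 macrocyclic aldol
Product: 54 macrocyclic 17,19-diol triyne
Conditions: Me4NBH(OAc)3, MeCN/AcOH (1:1), −30 °C
Reagents that add atoms: none
Why: Evans–Saksena reduction with intramolecular hydride delivery from the C19 alkoxyborohydride (C15 being silylated) should give the 17,19-anti diol and thus the 17,18-anti, 18,19-syn triad of the target.

Step 33
Reactants: 54 macrocyclic 17,19-diol triyne
Product: 55 deca(TBS) ether of the target
Conditions: H2 (1 atm), Pd/CaCO3 poisoned with Pb(OAc)2, quinoline, EtOAc, rt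
Reagents that add atoms: none
Why: Lindlar semi-hydrogenation adds hydrogen syn to each of the three alkynes and should give the C2=C3, C20=C21 and C38=C39 Z alkenes, while the trisubstituted C4=C5 alkene is not reduced.

Step 34
Reactants: 55 deca(TBS) ether of the target
Product: 56 CNP0071908.2
Conditions: HF·pyridine, pyridine, THF, 0 °C to rt
Reagents that add atoms: none
Why: Buffered fluoride-mediated global desilylation should remove all ten silyl ethers without lactone migration or isomerisation of the (2Z,4Z)-dienoate.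

**Compound list**

1 | (S)-epichlorohydrin | ClC[C@@H]1CO1 | starting material
2 | (S)-1-chloropent-4-en-2-ol | C=CC[C@H](O)CCl | intermediate
3 | (S)-2-allyloxirane | C=CC[C@H]1CO1 | intermediate
4 | (R)-epichlorohydrin | ClC[C@H]1CO1 | starting material
5 | 2-bromobut-1-ene | C=C(Br)CC | starting material
6 | (R)-1-chloro-4-methylidenehexan-2-ol | ClC[C@H](O)CC(=C)CC | intermediate
7 | (R)-2-(2-methylidenebutyl)oxirane | C1[C@H](O1)CC(=C)CC | intermediate
8 | 2-(tert-butyldimethylsilyl)-1,3-dithiane | CC(C)(C)[Si](C)(C)C1SCCCS1 | starting material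
9 | lithiodithiane: C13-lithiated 1,3-dithiane carrying the C14–C18 arm (C15 OTBS as in the target, C17 methylidene) | [Li]C1(SCCCS1)C[C@H](O[Si](C)(C)C(C)(C)C)CC(=C)CC | intermediate
10 | chloroalkoxide: lithium alkoxide of the C10 chloride C11 alcohol (dithiane at C13, C15 OTBS) | ClC[C@H](O[Li])CC1(SCCCS1)C[C@H](O[Si](C)(C)C(C)(C)C)CC(=C)CC | intermediate
11 | C10–C18 epoxy dithiane (C10–C11 oxirane, dithiane at C13, C15 OTBS, C17 methylidene; C11 and C15 as in the target) | C1[C@H](O1)CC2(SCCCS2)C[C@H](O[Si](C)(C)C(C)(C)C)CC(=C)CC | intermediate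
12 | lithiodithiane: C9-lithiated 1,3-dithiane carrying the C5–C8 arm (C7 OTBS as in the target, terminal vinyl) | C=CC[C@H](O[Si](C)(C)C(C)(C)C)CC1([Li])SCCCS1 | intermediate
13 | C5–C18 bis(dithiane) alcohol (dithianes at C9 and C13, C11 OH, C7 and C15 OTBS, vinyl at C5, methylidene on C17; C7, C11, C15 as in the target) | C=CC[C@H](O[Si](C)(C)C(C)(C)C)CC1(SCCCS1)C[C@H](O)CC2(SCCCS2)C[C@H](O[Si](C)(C)C(C)(C)C)CC(=C)CC | intermediate
14 | C5–C18 hydroxy diketone (ketones at C9 and C13, C11 OH, C7 and C15 OTBS) | C=CC[C@H](O[Si](C)(C)C(C)(C)C)CC(=O)C[C@H](O)CC(=O)C[C@H](O[Si](C)(C)C(C)(C)C)CC(=C)CC | intermediate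
15 | C5–C18 anti,anti-triol (C9, C11, C13 OH; C7 and C15 OTBS; all five carbinols as in the target) | C=CC[C@H](O[Si](C)(C)C(C)(C)C)C[C@@H](O)C[C@H](O)C[C@@H](O)C[C@H](O[Si](C)(C)C(C)(C)C)CC(=C)CC | intermediate
16 | C5–C18 pentakis(TBS ether) diene | C=CC[C@H](O[Si](C)(C)C(C)(C)C)C[C@@H](O[Si](C)(C)C(C)(C)C)C[C@H](O[Si](C)(C)C(C)(C)C)C[C@@H](O[Si](C)(C)C(C)(C)C)C[C@H](O[Si](C)(C)C(C)(C)C)CC(=C)CC | intermediate
17 | C5–C18 keto aldehyde (C5 aldehyde, C17 ethyl ketone, OTBS at C7, C9, C11, C13, C15) | O=CC[C@H](O[Si](C)(C)C(C)(C)C)C[C@@H](O[Si](C)(C)C(C)(C)C)C[C@H](O[Si](C)(C)C(C)(C)C)C[C@@H](O[Si](C)(C)C(C)(C)C)C[C@H](O[Si](C)(C)C(C)(C)C)CC(=O)CC | intermediate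
18 | C4–C18 (Z)-vinyl iodide ethyl ketone (iodine on C4 cis to C6; five OTBS; C17 ketone) | I/C(C)=C\C[C@H](O[Si](C)(C)C(C)(C)C)C[C@@H](O[Si](C)(C)C(C)(C)C)C[C@H](O[Si](C)(C)C(C)(C)C)C[C@@H](O[Si](C)(C)C(C)(C)C)C[C@H](O[Si](C)(C)C(C)(C)C)CC(=O)CC | intermediate
19 | 4-methoxybenzyl propargyl ether | C#CCOCc1ccc(OC)cc1 | starting material
20 | (R)-2-(2-bromoethyl)oxirane | C1[C@H](O1)CCBr | starting material
21 | C19–C25 bromo alcohol (C19 OPMB, C20≡C21, C23 OH as in the target, C25 Br) | COc1ccc(cc1)COCC#CC[C@H](O)CCBr | intermediate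
22 | C19–C25 bromide TBS ether | COc1ccc(cc1)COCC#CC[C@H](O[Si](C)(C)C(C)(C)C)CCBr | intermediate
23 | chlorohydrin: C19–C28 chain with C27 OH and C28 Cl | COc1ccc(cc1)COCC#CC[C@H](O[Si](C)(C)C(C)(C)C)CCC[C@H](O)CCl | intermediate
24 | C19–C28 epoxide (C27–C28 oxirane; C23 OTBS; C23 and C27 as in the target) | COc1ccc(cc1)COCC#CC[C@H](O[Si](C)(C)C(C)(C)C)CCC[C@H]1CO1 | intermediate
25 | trimethylsilylacetylene | C#C[Si](C)(C)C | starting material
26 | 1,5-dibromopentane | BrCCCCCBr | starting material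
27 | (7-bromohept-1-yn-1-yl)trimethylsilane | BrCCCCCC#C[Si](C)(C)C | intermediate
28 | (S)-2-(2-bromoethyl)oxirane | BrCC[C@H]1CO1 | starting material
29 | C29–C39 bromo alcohol (C29 Br, C31 OH as in the target, C38≡C39 SiMe3) | BrCC[C@H](O)CCCCCCC#C[Si](C)(C)C | intermediate
30 | C29–C39 bromide TBS ether | BrCC[C@H](O[Si](C)(C)C(C)(C)C)CCCCCCC#C[Si](C)(C)C | intermediate
31 | silylalkyne alcohol: C19–C39 chain with C27 OH and C39 SiMe3 | COc1ccc(cc1)COCC#CC[C@H](O[Si](C)(C)C(C)(C)C)CCC[C@H](O)CCC[C@H](O[Si](C)(C)C(C)(C)C)CCCCCCC#C[Si](C)(C)C | intermediate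
32 | C19–C39 alkynol (C27 OH, terminal C38≡C39 alkyne, OTBS at C23 and C31) | COc1ccc(cc1)COCC#CC[C@H](O[Si](C)(C)C(C)(C)C)CCC[C@H](O)CCC[C@H](O[Si](C)(C)C(C)(C)C)CCCCCCC#C | intermediate
33 | C19–C39 alkyne tris(TBS ether) (OTBS at C23, C27, C31, all as in the target) | COc1ccc(cc1)COCC#CC[C@H](O[Si](C)(C)C(C)(C)C)CCC[C@H](O[Si](C)(C)C(C)(C)C)CCC[C@H](O[Si](C)(C)C(C)(C)C)CCCCCCC#C | intermediate
34 | 6-bromohex-1-ene | C=CCCCCBr | starting material
35 | (R)-propylene oxide | C[C@@H]1CO1 | starting material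
36 | (R)-non-8-en-2-ol | C=CCCCCC[C@@H](C)O | intermediate
37 | (R)-tert-butyldimethyl(non-8-en-2-yloxy)silane | C=CCCCCC[C@@H](C)O[Si](C)(C)C(C)(C)C | intermediate
38 | (R)-7-(tert-butyldimethylsilyloxy)octanal | O=CCCCCC[C@@H](C)O[Si](C)(C)C(C)(C)C | intermediate
39 | (S)-4-benzyl-3-propanoyloxazolidin-2-one | CCC(=O)N1[C@@H](Cc2ccccc2)COC1=O | starting material
40 | syn-aldol imide (S)-4-benzyl-3-[(2S,3R,9R)-9-(tert-butyldimethylsilyloxy)-3-hydroxy-2-methyldecanoyl]oxazolidin-2-one | O=C(N1[C@@H](Cc2ccccc2)COC1=O)[C@@H](C)[C@H](O)CCCCC[C@@H](C)O[Si](C)(C)C(C)(C)C | intermediate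
41 | Weinreb amide (2S,3R,9R)-9-(tert-butyldimethylsilyloxy)-3-hydroxy-N-methoxy-N,2-dimethyldecanamide | CON(C)C(=O)[C@@H](C)[C@H](O)CCCCC[C@@H](C)O[Si](C)(C)C(C)(C)C | intermediate
42 | chloromethyl ketone (3S,4R,10R)-10-(tert-butyldimethylsilyloxy)-1-chloro-4-hydroxy-3-methylundecan-2-one | ClCC(=O)[C@@H](C)[C@H](O)CCCCC[C@@H](C)O[Si](C)(C)C(C)(C)C | intermediate
43 | chlorodiol: C40 chloride with C41 and C43 hydroxyls syn, C42 methyl, C49 OTBS (all as in the target) | ClC[C@@H]([C@@H](C)[C@H](O)CCCCC[C@@H](C)O[Si](C)(C)C(C)(C)C)O | intermediate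
44 | C40–C50 epoxy alcohol (C40–C41 oxirane, C43 OH, C49 OTBS; C41, C42, C43, C49 as in the target) | C1[C@@H]([C@@H](C)[C@H](O)CCCCC[C@@H](C)O[Si](C)(C)C(C)(C)C)O1 | intermediate
45 | C40–C50 epoxide bis(TBS ether) (OTBS at C43 and C49) | C1[C@@H]([C@@H](C)[C@H](O[Si](C)(C)C(C)(C)C)CCCCC[C@@H](C)O[Si](C)(C)C(C)(C)C)O1 | intermediate
46 | C19–C50 alcohol (C19 OPMB; alkynes C20≡C21 and C38≡C39; OTBS at C23, C27, C31, C43, C49; free C41 OH; all stereocentres as in the target) | COc1ccc(cc1)COCC#CC[C@H](O[Si](C)(C)C(C)(C)C)CCC[C@H](O[Si](C)(C)C(C)(C)C)CCC[C@H](O[Si](C)(C)C(C)(C)C)CCCCCCC#CC[C@@H]([C@@H](C)[C@H](O[Si](C)(C)C(C)(C)C)CCCCC[C@@H](C)O[Si](C)(C)C(C)(C)C)O | intermediate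
47 | propiolic acid | C#CC(=O)O | starting material
48 | C41 propiolate of 46 | COc1ccc(cc1)COCC#CC[C@H](O[Si](C)(C)C(C)(C)C)CCC[C@H](O[Si](C)(C)C(C)(C)C)CCC[C@H](O[Si](C)(C)C(C)(C)C)CCCCCCC#CC[C@@H]([C@@H](C)[C@H](O[Si](C)(C)C(C)(C)C)CCCCC[C@@H](C)O[Si](C)(C)C(C)(C)C)OC(=O)C#C | intermediate
49 | seco triyne ketone (C1–C50 acyclic ester: C2≡C3, (4Z)-alkene, C17 ethyl ketone, C19 OPMB, ten OTBS) | COc1ccc(cc1)COCC#CC[C@H](O[Si](C)(C)C(C)(C)C)CCC[C@H](O[Si](C)(C)C(C)(C)C)CCC[C@H](O[Si](C)(C)C(C)(C)C)CCCCCCC#CC[C@@H]([C@@H](C)[C@H](O[Si](C)(C)C(C)(C)C)CCCCC[C@@H](C)O[Si](C)(C)C(C)(C)C)OC(=O)C#C/C(C)=C\C[C@H](O[Si](C)(C)C(C)(C)C)C[C@@H](O[Si](C)(C)C(C)(C)C)C[C@H](O[Si](C)(C)C(C)(C)C)C[C@@H](O[Si](C)(C)C(C)(C)C)C[C@H](O[Si](C)(C)C(C)(C)C)CC(=O)CC | intermediate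
50 | seco propargylic alcohol (as 49 with free C19 OH) | OCC#CC[C@H](O[Si](C)(C)C(C)(C)C)CCC[C@H](O[Si](C)(C)C(C)(C)C)CCC[C@H](O[Si](C)(C)C(C)(C)C)CCCCCCC#CC[C@@H]([C@@H](C)[C@H](O[Si](C)(C)C(C)(C)C)CCCCC[C@@H](C)O[Si](C)(C)C(C)(C)C)OC(=O)C#C/C(C)=C\C[C@H](O[Si](C)(C)C(C)(C)C)C[C@@H](O[Si](C)(C)C(C)(C)C)C[C@H](O[Si](C)(C)C(C)(C)C)C[C@@H](O[Si](C)(C)C(C)(C)C)C[C@H](O[Si](C)(C)C(C)(C)C)CC(=O)CC | intermediate
51 | seco keto ynal (C19 aldehyde, C17 ethyl ketone) | O=CC#CC[C@H](O[Si](C)(C)C(C)(C)C)CCC[C@H](O[Si](C)(C)C(C)(C)C)CCC[C@H](O[Si](C)(C)C(C)(C)C)CCCCCCC#CC[C@@H]([C@@H](C)[C@H](O[Si](C)(C)C(C)(C)C)CCCCC[C@@H](C)O[Si](C)(C)C(C)(C)C)OC(=O)C#C/C(C)=C\C[C@H](O[Si](C)(C)C(C)(C)C)C[C@@H](O[Si](C)(C)C(C)(C)C)C[C@H](O[Si](C)(C)C(C)(C)C)C[C@@H](O[Si](C)(C)C(C)(C)C)C[C@H](O[Si](C)(C)C(C)(C)C)CC(=O)CC | intermediate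
52 | enol borinate: Z enol diisopinocampheylborinate of 51 (C17–O–B, C17=C18, oxygen cis to the C18 methyl) | O=CC#CC[C@H](O[Si](C)(C)C(C)(C)C)CCC[C@H](O[Si](C)(C)C(C)(C)C)CCC[C@H](O[Si](C)(C)C(C)(C)C)CCCCCCC#CC[C@@H]([C@@H](C)[C@H](O[Si](C)(C)C(C)(C)C)CCCCC[C@@H](C)O[Si](C)(C)C(C)(C)C)OC(=O)C#C/C(C)=C\C[C@H](O[Si](C)(C)C(C)(C)C)C[C@@H](O[Si](C)(C)C(C)(C)C)C[C@H](O[Si](C)(C)C(C)(C)C)C[C@@H](O[Si](C)(C)C(C)(C)C)C[C@H](O[Si](C)(C)C(C)(C)C)C/C(OB([C@@H]1C[C@@H]2C[C@H]([C@H]1C)C2(C)C)[C@@H]1C[C@@H]2C[C@H]([C@H]1C)C2(C)C)=C/C | intermediate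
53 | macrocyclic aldol (42-membered lactone; C17 ketone; C18 methyl and C19 OH syn, as in the target; three alkynes; ten OTBS) | O[C@@H]1C#CC[C@H](O[Si](C)(C)C(C)(C)C)CCC[C@H](O[Si](C)(C)C(C)(C)C)CCC[C@H](O[Si](C)(C)C(C)(C)C)CCCCCCC#CC[C@@H]([C@@H](C)[C@H](O[Si](C)(C)C(C)(C)C)CCCCC[C@@H](C)O[Si](C)(C)C(C)(C)C)OC(=O)C#C/C(C)=C\C[C@H](O[Si](C)(C)C(C)(C)C)C[C@@H](O[Si](C)(C)C(C)(C)C)C[C@H](O[Si](C)(C)C(C)(C)C)C[C@@H](O[Si](C)(C)C(C)(C)C)C[C@H](O[Si](C)(C)C(C)(C)C)CC(=O)[C@H]1C | intermediate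
54 | macrocyclic 17,19-diol triyne (C17, C18, C19 as in the target) | O[C@@H]1C#CC[C@H](O[Si](C)(C)C(C)(C)C)CCC[C@H](O[Si](C)(C)C(C)(C)C)CCC[C@H](O[Si](C)(C)C(C)(C)C)CCCCCCC#CC[C@@H]([C@@H](C)[C@H](O[Si](C)(C)C(C)(C)C)CCCCC[C@@H](C)O[Si](C)(C)C(C)(C)C)OC(=O)C#C/C(C)=C\C[C@H](O[Si](C)(C)C(C)(C)C)C[C@@H](O[Si](C)(C)C(C)(C)C)C[C@H](O[Si](C)(C)C(C)(C)C)C[C@@H](O[Si](C)(C)C(C)(C)C)C[C@H](O[Si](C)(C)C(C)(C)C)C[C@@H](O)[C@H]1C | intermediate
55 | deca(TBS) ether of the target (OTBS at C7, C9, C11, C13, C15, C23, C27, C31, C43, C49; free OH at C17 and C19; 2Z,4Z,20Z,38Z) | CC1=C/C[C@H](O[Si](C)(C)C(C)(C)C)C[C@@H](O[Si](C)(C)C(C)(C)C)C[C@H](O[Si](C)(C)C(C)(C)C)C[C@@H](O[Si](C)(C)C(C)(C)C)C[C@H](O[Si](C)(C)C(C)(C)C)C[C@@H](O)[C@@H](C)[C@H](O)/C=C\C[C@H](O[Si](C)(C)C(C)(C)C)CCC[C@H](O[Si](C)(C)C(C)(C)C)CCC[C@H](O[Si](C)(C)C(C)(C)C)CCCCCC/C=C\C[C@@H]([C@@H](C)[C@H](O[Si](C)(C)C(C)(C)C)CCCCC[C@@H](C)O[Si](C)(C)C(C)(C)C)OC(=O)/C=C\1 | intermediate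
56 | CNP0071908.2 | CC1=C/C[C@H](O)C[C@@H](O)C[C@H](O)C[C@@H](O)C[C@H](O)C[C@@H](O)[C@@H](C)[C@H](O)/C=C\C[C@H](O)CCC[C@H](O)CCC[C@H](O)CCCCCC/C=C\C[C@@H]([C@@H](C)[C@H](O)CCCCC[C@@H](C)O)OC(=O)/C=C\1 | target

**Summary**

Total step count: 34. Longest linear sequence: 17 steps (steps 18–25, then 26–34).

Steps most likely to fail:

1. Step 31 (macro-aldol). Enolisation may occur partly at C16 and be followed by β-elimination of the C15 silyloxy group. The reagent may fail to override the conformational preferences of the 42-membered transition state, giving poor facial selectivity. Slow bimolecular enolisation at high dilution may also let oligomerisation compete. The fallback sets out from 49 and comes back at 53. It fixes the enolate position before the aldehyde is unveiled and generates the enolate without base. Ketone 49 is enolised with Bu2BOTf and i-Pr2NEt and the enol borinate is quenched with N-bromosuccinimide to the C18 bromo ketone F1, any C16 regioisomer being removed at this acyclic stage. DDQ then gives the bromo propargylic alcohol F2 and Dess–Martin oxidation the bromo keto ynal F3. SmI2 in THF at −78 °C under high dilution reduces the carbon–bromine bond to a trivalent samarium enolate, which closes the same C18–C19 bond in an intramolecular Reformatsky-type aldol through a chelated chair. This should give 53 after separation from its C18/C19 diastereomers.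

2. Step 28 (Sonogashira coupling of the propiolate). The terminal alkynoate may add the amine in a Michael reaction, oligomerise, or homocouple at copper faster than it transmetalates to palladium. The fallback sets out from 18 and 46 and comes back at 49. It makes the C3–C4 bond with a well-behaved alkyne and moves the fragment union to the ester bond. Sonogashira coupling of 18 with propargyl alcohol (PdCl2(PPh3)2, CuI, Et3N) should give the enynol F4. MnO2 oxidises it to the enynal F5, and Pinnick oxidation (NaClO2, NaH2PO4, 2-methylbut-2-ene) gives the enynoic acid F6. Yamaguchi esterification of F6 with 46 (2,4,6-trichlorobenzoyl chloride, Et3N, DMAP) then gives 49.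

3. Step 33 (triple Lindlar reduction). The conjugated C2–C5 enyne may be over-reduced, the hindered C38≡C39 alkyne may react incompletely, and the dienoate may isomerise from Z to E on the catalyst surface; products of this kind would be hard to separate at the macrocycle stage. The fallback sets out from 50 and comes back at 55. It moves the semi-hydrogenation to the acyclic stage and runs the ring closure on a Z enal. Alcohol 50 is reduced under the same poisoned-palladium conditions to the (2Z,4Z,20Z,38Z) allylic alcohol F7, from which partly or over-reduced material is removed by chromatography. MnO2 gives the Z enal F8, and the (−)-Ipc2BOTf macro-aldol of step 31 applied to F8 gives the macrocyclic aldol F9. Evans–Saksena reduction of F9 gives 55.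

Further compounds

F1 | step 31 | C18 bromo ketone of 49 (bromine on C18, either configuration) | COc1ccc(cc1)COCC#CC[C@H](O[Si](C)(C)C(C)(C)C)CCC[C@H](O[Si](C)(C)C(C)(C)C)CCC[C@H](O[Si](C)(C)C(C)(C)C)CCCCCCC#CC[C@@H]([C@@H](C)[C@H](O[Si](C)(C)C(C)(C)C)CCCCC[C@@H](C)O[Si](C)(C)C(C)(C)C)OC(=O)C#C/C(C)=C\C[C@H](O[Si](C)(C)C(C)(C)C)C[C@@H](O[Si](C)(C)C(C)(C)C)C[C@H](O[Si](C)(C)C(C)(C)C)C[C@@H](O[Si](C)(C)C(C)(C)C)C[C@H](O[Si](C)(C)C(C)(C)C)CC(=O)C(Br)C
F2 | step 31 | bromo propargylic alcohol (F1 with free C19 OH) | OCC#CC[C@H](O[Si](C)(C)C(C)(C)C)CCC[C@H](O[Si](C)(C)C(C)(C)C)CCC[C@H](O[Si](C)(C)C(C)(C)C)CCCCCCC#CC[C@@H]([C@@H](C)[C@H](O[Si](C)(C)C(C)(C)C)CCCCC[C@@H](C)O[Si](C)(C)C(C)(C)C)OC(=O)C#C/C(C)=C\C[C@H](O[Si](C)(C)C(C)(C)C)C[C@@H](O[Si](C)(C)C(C)(C)C)C[C@H](O[Si](C)(C)C(C)(C)C)C[C@@H](O[Si](C)(C)C(C)(C)C)C[C@H](O[Si](C)(C)C(C)(C)C)CC(=O)C(Br)C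
F3 | step 31 | bromo keto ynal (C19 aldehyde, C18 bromide) | O=CC#CC[C@H](O[Si](C)(C)C(C)(C)C)CCC[C@H](O[Si](C)(C)C(C)(C)C)CCC[C@H](O[Si](C)(C)C(C)(C)C)CCCCCCC#CC[C@@H]([C@@H](C)[C@H](O[Si](C)(C)C(C)(C)C)CCCCC[C@@H](C)O[Si](C)(C)C(C)(C)C)OC(=O)C#C/C(C)=C\C[C@H](O[Si](C)(C)C(C)(C)C)C[C@@H](O[Si](C)(C)C(C)(C)C)C[C@H](O[Si](C)(C)C(C)(C)C)C[C@@H](O[Si](C)(C)C(C)(C)C)C[C@H](O[Si](C)(C)C(C)(C)C)CC(=O)C(Br)C
F4 | step 28 | C1–C18 enynol (C1 primary alcohol, C2≡C3, (4Z)-alkene, C17 ketone) | OCC#C/C(C)=C\C[C@H](O[Si](C)(C)C(C)(C)C)C[C@@H](O[Si](C)(C)C(C)(C)C)C[C@H](O[Si](C)(C)C(C)(C)C)C[C@@H](O[Si](C)(C)C(C)(C)C)C[C@H](O[Si](C)(C)C(C)(C)C)CC(=O)CC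
F5 | step 28 | C1–C18 enynal | O=CC#C/C(C)=C\C[C@H](O[Si](C)(C)C(C)(C)C)C[C@@H](O[Si](C)(C)C(C)(C)C)C[C@H](O[Si](C)(C)C(C)(C)C)C[C@@H](O[Si](C)(C)C(C)(C)C)C[C@H](O[Si](C)(C)C(C)(C)C)CC(=O)CC
F6 | step 28 | C1–C18 enynoic acid | OC(=O)C#C/C(C)=C\C[C@H](O[Si](C)(C)C(C)(C)C)C[C@@H](O[Si](C)(C)C(C)(C)C)C[C@H](O[Si](C)(C)C(C)(C)C)C[C@@H](O[Si](C)(C)C(C)(C)C)C[C@H](O[Si](C)(C)C(C)(C)C)CC(=O)CC
F7 | step 33 | seco (2Z,4Z,20Z,38Z) allylic alcohol (free C19 OH, C17 ketone) | OC/C=C\C[C@H](O[Si](C)(C)C(C)(C)C)CCC[C@H](O[Si](C)(C)C(C)(C)C)CCC[C@H](O[Si](C)(C)C(C)(C)C)CCCCCC/C=C\C[C@@H]([C@@H](C)[C@H](O[Si](C)(C)C(C)(C)C)CCCCC[C@@H](C)O[Si](C)(C)C(C)(C)C)OC(=O)/C=C\C(C)=C/C[C@H](O[Si](C)(C)C(C)(C)C)C[C@@H](O[Si](C)(C)C(C)(C)C)C[C@H](O[Si](C)(C)C(C)(C)C)C[C@@H](O[Si](C)(C)C(C)(C)C)C[C@H](O[Si](C)(C)C(C)(C)C)CC(=O)CC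
F8 | step 33 | seco Z enal (C19 aldehyde) | O=C/C=C\C[C@H](O[Si](C)(C)C(C)(C)C)CCC[C@H](O[Si](C)(C)C(C)(C)C)CCC[C@H](O[Si](C)(C)C(C)(C)C)CCCCCC/C=C\C[C@@H]([C@@H](C)[C@H](O[Si](C)(C)C(C)(C)C)CCCCC[C@@H](C)O[Si](C)(C)C(C)(C)C)OC(=O)/C=C\C(C)=C/C[C@H](O[Si](C)(C)C(C)(C)C)C[C@@H](O[Si](C)(C)C(C)(C)C)C[C@H](O[Si](C)(C)C(C)(C)C)C[C@@H](O[Si](C)(C)C(C)(C)C)C[C@H](O[Si](C)(C)C(C)(C)C)CC(=O)CC
F9 | step 33 | macrocyclic aldol with the four Z alkenes in place (C17 ketone, C19 OH) | O[C@@H]1/C=C\C[C@H](O[Si](C)(C)C(C)(C)C)CCC[C@H](O[Si](C)(C)C(C)(C)C)CCC[C@H](O[Si](C)(C)C(C)(C)C)CCCCCC/C=C\C[C@@H]([C@@H](C)[C@H](O[Si](C)(C)C(C)(C)C)CCCCC[C@@H](C)O[Si](C)(C)C(C)(C)C)OC(=O)/C=C\C(C)=C/C[C@H](O[Si](C)(C)C(C)(C)C)C[C@@H](O[Si](C)(C)C(C)(C)C)C[C@H](O[Si](C)(C)C(C)(C)C)C[C@@H](O[Si](C)(C)C(C)(C)C)C[C@H](O[Si](C)(C)C(C)(C)C)CC(=O)[C@H]1C
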